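**Assumption:** commercial (R)-(−)-linalool of ≥95% ee is used; it is the only source of chirality, so the product ee equals the linalool ee. Target = (2R,3′E,7′E)-β-tocotrienol.

## Retrosynthetic overview
1. C6–OH ⇐ C6–Br: an aryl bromide serves as the phenol surrogate and is hydroxylated in the last step.
2. Side chain: terminal isopropylidene ⇐ Wittig; both (E)-trisubstituted alkenes and the C5′–C6′ and C9′–C10′ bonds ⇐ two iterative Johnson–Claisen [3,3] rearrangements of isopropenyl carbinols (key steps).
3. First carbinol ⇐ chroman propanal ⇐ ozonolysis of the linalool prenyl group.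
4. Dihydropyran ring (the only ring formed; the arene is bought) ⇐ intramolecular Cu-catalysed O-arylation by linalool's own tertiary OH, so the C2–O bond is never broken.
5. C4–C4a ⇐ hydroboration / B-alkyl Suzuki of the (R)-linalool vinyl group with a symmetry-derived iodo-dibromoxylene.

## Route

**Step 1**
Reactants: 1, 1,4-dibromo-2,5-dimethylbenzene
Product: 2, 1,4-dibromo-3-iodo-2,5-dimethylbenzene
Conditions: NIS (1.0 equiv), TfOH, CH2Cl2, 0 °C → rt
Reagents that add atoms: N-iodosuccinimide, O=C1CCC(=O)N1I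
Why: Electrophilic aromatic iodination; the two ring C–H positions are symmetry-equivalent, so only one mono-iodide can form, and the iodine marks the adjacent bromine as the future C8a.

**Step 2**
Reactants: 3, (R)-(−)-linalool; 2, 1,4-dibromo-3-iodo-2,5-dimethylbenzene
Product: 4, (3R)-1-(2,5-dibromo-3,6-dimethylphenyl)-3,7-dimethyloct-6-en-3-ol
Conditions: 9-BBN (2.2 equiv), THF, 0 °C → rt; then 2 (1.1 equiv), Pd(dppf)Cl2 (5 mol %), AsPh3, aq Cs2CO3, DMF, 50 °C
Reagents that add atoms: none (9-BBN delivers only H)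
Why: Anti-Markovnikov hydroboration selective for the monosubstituted vinyl group, then B-alkyl Suzuki–Miyaura coupling at C–I in preference to C–Br; the stereocentre is not involved.

**Step 3**
Reactants: 4
Product: 5, (2R)-6-bromo-2,5,8-trimethyl-2-(4-methylpent-3-en-1-yl)chromane
Conditions: CuI (20 mol %), 3,4,7,8-tetramethyl-1,10-phenanthroline (40 mol %), Cs2CO3, toluene, 110 °C
Reagents that add atoms: none
Why: Intramolecular Ullmann-type C–O coupling; the tertiary alkoxide can reach only the ortho bromide (six-membered ring), and the O–C2 bond is untouched, so configuration is retained.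

**Step 4**
Reactants: 5
Product: 6, 3-[(2S)-6-bromo-2,5,8-trimethylchroman-2-yl]propanal (descriptor changes by CIP priority only; same spatial arrangement)
Conditions: O3, CH2Cl2/MeOH, −78 °C (Sudan III end-point); then Me2S, −78 °C → rt
Reagents that add atoms: ozone, [O-][O+]=O
Why: Ozonolysis of the only alkene (trisubstituted, far more reactive than the arene) gives the aldehyde and acetone.

**Step 5**
Reactants: 6; 7, isopropenylmagnesium bromide
Product: 8, 5-[(2S)-6-bromo-2,5,8-trimethylchroman-2-yl]-2-methylpent-1-en-3-ol (about 1:1 carbinol epimers)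
Conditions: 7 (1.3 equiv), THF, −78 → 0 °C
Reagents that add atoms: isopropenylmagnesium bromide, CC(=C)[Mg]Br
Why: Grignard 1,2-addition; the new carbinol centre is uncontrolled but becomes sp2 in step 6, so it does not matter.

**Step 6**
Reactants: 8; 9, triethyl orthoacetate
Product: 10, ethyl (4E)-7-[(2R)-6-bromo-2,5,8-trimethylchroman-2-yl]-4-methylhept-4-enoate
Conditions: MeC(OEt)3 (6 equiv), EtCO2H (10 mol %), 140 °C, EtOH distilled off
Reagents that add atoms: triethyl orthoacetate, CCOC(C)(OCC)OCC
Why: Johnson–Claisen [3,3]-sigmatropic rearrangement forms C5′–C6′; the chair transition state with the carbinol substituent equatorial gives the (E)-trisubstituted C3′=C4′ alkene (typically ≥97:3).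

**Step 7**
Reactants: 10
Product: 11, (4E)-7-[(2R)-6-bromo-2,5,8-trimethylchroman-2-yl]-4-methylhept-4-enal
Conditions: DIBAL-H (1.1 equiv), CH2Cl2, −78 °C; MeOH, then Rochelle salt
Reagents that add atoms: none
Why: Partial reduction of the ester through the aluminium hemiacetal, which is stable at −78 °C; aryl bromide and alkene are inert.

**Step 8**
Reactants: 11; 7, isopropenylmagnesium bromide
Product: 12, (6E)-9-[(2R)-6-bromo-2,5,8-trimethylchroman-2-yl]-2,6-dimethylnona-1,6-dien-3-ol (about 1:1 carbinol epimers)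
Conditions: 7 (1.3 equiv), THF, −78 → 0 °C
Reagents that add atoms: isopropenylmagnesium bromide, CC(=C)[Mg]Br
Why: Grignard addition sets up the second Claisen substrate; the carbinol centre is again destroyed in the next step.

**Step 9**
Reactants: 12; 9, triethyl orthoacetate
Product: 13, ethyl (4E,8E)-11-[(2R)-6-bromo-2,5,8-trimethylchroman-2-yl]-4,8-dimethylundeca-4,8-dienoate
Conditions: MeC(OEt)3 (6 equiv), EtCO2H (10 mol %), 140 °C, EtOH distilled off
Reagents that add atoms: triethyl orthoacetate, CCOC(C)(OCC)OCC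
Why: Second Johnson–Claisen [3,3] rearrangement forms C9′–C10′ and the (E)-C7′=C8′ alkene by the same chair control; the existing alkene is not affected.

**Step 10**
Reactants: 13
Product: 14, (4E,8E)-11-[(2R)-6-bromo-2,5,8-trimethylchroman-2-yl]-4,8-dimethylundeca-4,8-dienal
Conditions: DIBAL-H (1.1 equiv), CH2Cl2, −78 °C; MeOH, then Rochelle salt
Reagents that add atoms: none
Why: Partial ester reduction as in step 7.

**Step 11**
Reactants: 14; 15, isopropyltriphenylphosphonium iodide
Product: 16, (2R)-6-bromo-2,5,8-trimethyl-2-[(3E,7E)-4,8,12-trimethyltrideca-3,7,11-trien-1-yl]chromane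
Conditions: 15 (1.5 equiv), n-BuLi (1.4 equiv), THF, 0 °C; then 14, −78 °C → rt
Reagents that add atoms: isopropyltriphenylphosphonium iodide, CC(C)[P+](c1ccccc1)(c1ccccc1)c1ccccc1.[I-]
Why: Wittig olefination installs the terminal isopropylidene, which has no geometry to control; the ylide does not touch the aryl bromide.

**Step 12**
Reactants: 16
Product: 17, (2R)-β-tocotrienol, (2R)-2,5,8-trimethyl-2-[(3E,7E)-4,8,12-trimethyltrideca-3,7,11-trien-1-yl]chroman-6-ol
Conditions: t-BuLi (2.1 equiv), THF, −78 °C; B(OMe)3, −78 °C → rt; then H2O2, aq NaOH, 0 °C; NH4Cl work-up under N2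
Reagents that add atoms: hydrogen peroxide, OO (phenolic O; trimethyl borate, COB(OC)OC, is transient)
Why: Halogen–lithium exchange, borylation and oxidative 1,2-aryl migration from boron to oxygen (ipso-hydroxylation); isolated trisubstituted alkenes and the chroman ether are inert to ArLi at −78 °C and to basic peroxide.

## Compound list
1 | 1,4-dibromo-2,5-dimethylbenzene | Cc1cc(Br)c(C)cc1Br | starting material
2 | 1,4-dibromo-3-iodo-2,5-dimethylbenzene | Cc1cc(Br)c(C)c(I)c1Br | intermediate
3 | (R)-(−)-linalool, (3R)-3,7-dimethylocta-1,6-dien-3-ol | CC(C)=CCC[C@@](C)(O)C=C | starting material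
4 | (3R)-1-(2,5-dibromo-3,6-dimethylphenyl)-3,7-dimethyloct-6-en-3-ol | CC(C)=CCC[C@@](C)(O)CCc1c(C)c(Br)cc(C)c1Br | intermediate
5 | (2R)-6-bromo-2,5,8-trimethyl-2-(4-methylpent-3-en-1-yl)chromane | CC(C)=CCC[C@]1(C)CCc2c(C)c(Br)cc(C)c2O1 | intermediate
6 | 3-[(2S)-6-bromo-2,5,8-trimethylchroman-2-yl]propanal | O=CCC[C@]1(C)CCc2c(C)c(Br)cc(C)c2O1 | intermediate
7 | isopropenylmagnesium bromide | CC(=C)[Mg]Br | starting material
8 | 5-[(2S)-6-bromo-2,5,8-trimethylchroman-2-yl]-2-methylpent-1-en-3-ol (carbinol epimer mixture) | C=C(C)C(O)CC[C@]1(C)CCc2c(C)c(Br)cc(C)c2O1 | intermediate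
9 | triethyl orthoacetate | CCOC(C)(OCC)OCC | starting material
10 | ethyl (4E)-7-[(2R)-6-bromo-2,5,8-trimethylchroman-2-yl]-4-methylhept-4-enoate | CCOC(=O)CC/C(C)=C/CC[C@]1(C)CCc2c(C)c(Br)cc(C)c2O1 | intermediate
11 | (4E)-7-[(2R)-6-bromo-2,5,8-trimethylchroman-2-yl]-4-methylhept-4-enal | O=CCC/C(C)=C/CC[C@]1(C)CCc2c(C)c(Br)cc(C)c2O1 | intermediate
12 | (6E)-9-[(2R)-6-bromo-2,5,8-trimethylchroman-2-yl]-2,6-dimethylnona-1,6-dien-3-ol (carbinol epimer mixture) | C=C(C)C(O)CC/C(C)=C/CC[C@]1(C)CCc2c(C)c(Br)cc(C)c2O1 | intermediate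
13 | ethyl (4E,8E)-11-[(2R)-6-bromo-2,5,8-trimethylchroman-2-yl]-4,8-dimethylundeca-4,8-dienoate | CCOC(=O)CC/C(C)=C/CC/C(C)=C/CC[C@]1(C)CCc2c(C)c(Br)cc(C)c2O1 | intermediate
14 | (4E,8E)-11-[(2R)-6-bromo-2,5,8-trimethylchroman-2-yl]-4,8-dimethylundeca-4,8-dienal | O=CCC/C(C)=C/CC/C(C)=C/CC[C@]1(C)CCc2c(C)c(Br)cc(C)c2O1 | intermediate
15 | isopropyltriphenylphosphonium iodide | CC(C)[P+](c1ccccc1)(c1ccccc1)c1ccccc1.[I-] | starting material
16 | (2R)-6-bromo-2,5,8-trimethyl-2-[(3E,7E)-4,8,12-trimethyltrideca-3,7,11-trien-1-yl]chromane | CC(C)=CCC/C(C)=C/CC/C(C)=C/CC[C@]1(C)CCc2c(C)c(Br)cc(C)c2O1 | intermediate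
17 | (2R)-β-tocotrienol | CC(C)=CCC/C(C)=C/CC/C(C)=C/CC[C@]1(C)CCc2c(C)c(O)cc(C)c2O1 | target

## Summary
Total steps: 12. Longest linear sequence: 12 (from 1; 11 from (R)-linalool).

Steps most likely to fail, with fallbacks:
1. **Step 3** (Cu O-arylation by a tertiary alcohol at a di-ortho-substituted bromide, with a second bromide present). Fallback: close the ring through a quinone instead.
   - Use 1-iodo-2,5-dimethoxy-3,6-dimethylbenzene in step 2, then oxidise with CAN to the quinone.
   - Let the tertiary OH add to the quinone carbonyl as a cyclic ketal (MeOH/HC(OMe)3/H+) and reduce (Zn/AcOH) to the 6-chromanol; the C2–O bond is still never broken.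
   - Carry the phenol as its TBS ether and finish with TBAF in place of step 12.
2. **Step 12** (late-stage Br → OH on the air-sensitive triene). Fallback: do the bromide-to-phenol exchange on the robust bromochroman 5, protect as the TBS ether, run steps 4–11 on the silyl ether and end with TBAF.
3. **Step 2** (B-alkyl Suzuki at a hindered iodide flanked by Me and Br, with a free tertiary OH). Fallback: Heck arylation of the linalool vinyl group with 2 to give the (E)-styrenyl tertiary alcohol, then diimide reduction of that disubstituted alkene (the trisubstituted one is spared) to reach 4.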